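**Retrosynthetic overview**

1. The C15 ketone, the two acetates and the free C6 hydroxyl are late adjustments of a silyl-protected 16-ene lactone (allylic oxidation at C15, silyl/acetyl exchange, final desilylation).
2. Ring D (C8–C15–C16–C13) comes from a 5-exo vinyl-radical closure of a 2-bromoallyl group placed on C8 by lactone enolate alkylation; ring C is the 1,4-cyclohexadiene ring of the acid partner.
3. Key disconnection C9–C10: the δ-lactone (C7, C8, C9, C10, C20, O) is opened at C9–C10 to an ester of cyclohexa-1,4-diene-1-carboxylic acid with a C1/C10-epoxy C20-alcohol; in the forward sense, reductive epoxide opening gives the C10 radical, which closes the lactone 6-endo onto C9.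
4. Enabling feature: the C1 oxygen is vicinal to quaternary C10, so a C1–C10 epoxide is a latent C10 radical that leaves the C1–O bond in place; C9 is the β-carbon of the lactone carbonyl C7, which the C20–O ester link already holds next to C10.
5. Ring A (C4 and C5 stereocentres, C10=C1 alkene, C6 and C20 oxygens) comes from an enantioselective Diels–Alder reaction of 3-vinyl-2,5-dihydrofuran with methacrolein. Ring order: ring A, lactone ring (ring C carried in preformed), ring D.

Key step: step 9

**Remarks**

- Carbon numbers C1–C20 are the ent-kaurane numbers of the target carbons: C7 lactone carbonyl, C20 lactone OCH2, C6 the CH2OH carbon, C19 the CH2OAc carbon, C15 ketone, C17 exocyclic CH2.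
- Assumption: the (R)-configured oxazaborolidinium catalyst is taken to give the (3aS,4R) adduct in step 2; if its facial sense is the opposite, the mirror-image catalyst is used.
- The C8 configuration drawn for the step 9 and step 10 products is the expected cis-fused epimer; it is erased by enolisation in step 11.

**Route**

Step 1
Reactants: 1 allyl propargyl ether
Product: 2 3-vinyl-2,5-dihydrofuran
Conditions: second-generation Grubbs catalyst (2 mol%), ethylene (1 atm), CH2Cl2, rt
Reagents that add atoms: none
Why: Ring-closing enyne metathesis in the exo mode should convert the 1,6-enyne into the 1-vinylcycloalkene-type diene, a conversion known for this very substrate.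

Step 2
Reactants: 2 3-vinyl-2,5-dihydrofuran; 3 methacrolein
Product: 4 (3aS,4R)-4-methyl-1,3,3a,4,5,6-hexahydroisobenzofuran-4-carbaldehyde
Conditions: (R)-o-tolyl-oxazaborolidinium triflimide from (R)-α,α-diphenylprolinol (20 mol%), CH2Cl2, −78 → −40 °C
Reagents that add atoms: none
Why: Catalytic enantioselective Diels–Alder reaction of a 2-substituted acrolein, in which the "ortho" orientation typical of 1-vinylcycloalkenes joins the formyl-bearing carbon (C4) to C5, the endo position of the complexed formyl group places CHO cis to the ring CH2O arm at C5, and the catalyst face shielding sets the absolute configuration.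

Step 3
Reactants: 4 aldehyde
Product: 5 [(3aR,4R)-4-methyl-1,3,3a,4,5,6-hexahydroisobenzofuran-4-yl]methanol
Conditions: NaBH4, MeOH, 0 °C
Reagents that add atoms: none
Why: Hydride reduction of the non-enolisable neopentyl aldehyde should give the C19 alcohol without touching the stereocentres.

Step 4
Reactants: 5 alcohol
Product: 6 tert-butyldimethylsilyl ether of 5
Conditions: TBSCl, imidazole, DMF, rt
Reagents that add atoms: tert-butyldimethylsilyl chloride, CC(C)(C)[Si](C)(C)Cl
Why: Standard silylation protects the C19 hydroxyl with a group that is later removed by acid while a TBDPS ether stays.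

Step 5
Reactants: 7 buta-1,3-diene; 8 propiolic acid
Product: 9 cyclohexa-1,4-diene-1-carboxylic acid
Conditions: toluene, hydroquinone (cat.), sealed tube, 90 °C
Reagents that add atoms: none
Why: Diels–Alder reaction of butadiene with an acetylenic dienophile should give the skipped diene acid directly, with the enoate C8=C9 and the C12=C13 alkene needed later.

Step 6
Reactants: 6 silyl ether; 9 cyclohexa-1,4-diene-1-carboxylic acid
Product: 11 allylic ester with free C6 hydroxyl, via bromo alcohol 10 (not isolated)
Conditions: Me2BBr, CH2Cl2, −78 °C, NaHCO3 wash; crude 10 added to 9 and Cs2CO3 (0.55 equiv) in DMF, 0 °C → rt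
Reagents that add atoms: dimethylboron bromide, CB(C)Br (gives the bromine of 10, which is lost again on the way to 11)
Why: Bromoborane cleavage of a cyclic ether should occur at the allylic C20–O bond and free the C6 hydroxyl, and the primary allylic bromide should then undergo SN2 carboxylate alkylation to install the C20–O–C7 ester.

Step 7
Reactants: 11 allylic ester
Product: 12 C1/C10 epoxide with oxygen syn to the C5 CH2OH group
Conditions: VO(acac)2 (5 mol%), t-BuOOH, CH2Cl2, 0 °C → rt
Reagents that add atoms: tert-butyl hydroperoxide, CC(C)(C)OO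
Why: Hydroxyl-directed vanadium-catalysed epoxidation by the homoallylic C6 hydroxyl should deliver oxygen only to the nearby trisubstituted C10=C1 alkene and to the face syn to CH2OH, which fixes the later C1 configuration.

Step 8
Reactants: 12 epoxy alcohol
Product: 13 tert-butyldiphenylsilyl ether of 12
Conditions: TBDPSCl, imidazole, DMF, rt
Reagents that add atoms: tert-butyldiphenylsilyl chloride, CC(C)(C)[Si](Cl)(c1ccccc1)c1ccccc1
Why: Silylation under non-acidic conditions should protect C6–OH with a group that outlasts the later acid removal of the TBS and TES ethers.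

Step 9
Reactants: 13 epoxy ester
Product: 14 spirolactone with free C1 hydroxyl
Conditions: Cp2TiCl2 (0.2 equiv), Mn dust, 2,4,6-collidine·HCl, THF, 45 °C, slow addition of 13 (final 0.005 M)
Reagents that add atoms: none
Why: Proposed new method: Cp2TiCl (trivalent titanium, regenerated by Mn and collidinium chloride) should open the C1–C10 epoxide homolytically to the tertiary C10 radical with the C1–O–Ti bond retained, the radical should add through the C20–O–C7 ester tether to C9 of the enoate, and the resulting C8 α-ester radical should be reduced to a titanium enolate and protonated; the closest known reaction type is the Cp2TiCl-mediated reductive coupling of epoxides with acrylates followed by lactonisation, here made intramolecular so that the C–C bond formation itself closes the lactone, which has not been shown through an ester tether. The δ-lactone closes in the 6-endo-trig mode, favoured over 5-exo because attack at the fully substituted C8 is hindered and only attack at C9 gives the stabilised α-ester radical. C1 keeps the configuration of the epoxide oxygen, C10 is set by attack on the face of the planar radical opposite to both flanking substituents (C1–OTi and C5–CH2OSi), and C9 is set in an envelope transition state that keeps the bulky C4/C5 arm of ring A outside ring C and only the small C1/C2 arm above it; C8 is a protonation centre that step 11 erases. The step needs cyclisation to outrun reduction or hydrogen abstraction of the C10 radical, which is slowed by the s-trans preference of the ester: the tertiary β-titanoxy radical is long-lived towards Cp2TiCl, the titanium concentration is kept catalytic, high dilution limits hydrogen transfer from the bis-allylic CH2 groups of a second molecule, and warming populates the reactive ester rotamer.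

Step 10
Reactants: 14 spirolactone alcohol
Product: 15 triethylsilyl ether of 14
Conditions: TESOTf, 2,6-lutidine, CH2Cl2, −78 °C
Reagents that add atoms: triethylsilyl trifluoromethanesulfonate, CC[Si](CC)(CC)OS(=O)(=O)C(F)(F)F
Why: Silyl triflate silylation should protect the hindered C1 hydroxyl so that the lactone can be enolised cleanly.

Step 11
Reactants: 15 silyl-protected spirolactone
Product: 16 C8-(2-bromoallyl) lactone
Conditions: LiN(i-Pr)2 (LDA), THF/HMPA, −78 °C; then 2,3-dibromopropene, −78 → −40 °C
Reagents that add atoms: 2,3-dibromopropene, C=C(Br)CBr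
Why: Lactone enolate alkylation should create the C8 quaternary centre with the electrophile entering the face of the ring-fusion enolate away from the fold of ring C, which gives the cis-fused product with C15 cis to H9.

Step 12
Reactants: 16 vinyl bromide
Product: 17 16-methylene bicyclo[3.2.1]octane lactone
Conditions: Bu3SnH (1.5 equiv), AIBN (0.1 equiv), benzene, 80 °C, 0.02 M
Reagents that add atoms: none
Why: 5-exo-trig cyclisation of the C16 vinyl radical onto C13 of the C12=C13 alkene should close ring D, the one-carbon tether forcing the cis bridge and so fixing C13, while a high stannane concentration traps the kinetic radical before rearrangement.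

Step 13
Reactants: 17 tris-silyl ether
Product: 19 1,19-diacetate with C6–OTBDPS, via diol 18 (not isolated)
Conditions: CSA (0.1 equiv), MeOH/CH2Cl2, 0 °C → rt; evaporate; Ac2O, pyridine, DMAP (cat.), CH2Cl2, rt
Reagents that add atoms: acetic anhydride, CC(=O)OC(C)=O
Why: Acid-catalysed methanolysis should remove the secondary TES and primary TBS ethers while the TBDPS ether survives, and acetylation of the two freed hydroxyls then installs both acetates of the target.

Step 14
Reactants: 19 diacetate
Product: 21 15-oxo-16-ene with C6–OTBDPS, via allylic alcohol 20 (not isolated)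
Conditions: SeO2 (0.5 equiv), t-BuOOH, CH2Cl2, rt; filter; Dess–Martin periodinane, CH2Cl2, 0 °C → rt
Reagents that add atoms: tert-butyl hydroperoxide, CC(C)(C)OO
Why: SeO2 allylic oxidation (ene reaction then [2,3]-shift) should hydroxylate C15, the only allylic position that can react because C13 is a bridgehead, and Dess–Martin oxidation then gives the α-methylene ketone whatever the C15 configuration.

Step 15
Reactants: 21 silyl-protected enone
Product: 22 target CNP0105570.2
Conditions: HF·pyridine, THF/pyridine, 0 °C → rt
Reagents that add atoms: none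
Why: Buffered fluoride desilylation should free the C6 hydroxyl without affecting the acetates, the lactone or the enone.

**Compound list**

1 | allyl propargyl ether | C=CCOCC#C | starting material
2 | 3-vinyl-2,5-dihydrofuran | C=CC1=CCOC1 | intermediate
3 | methacrolein | CC(=C)C=O | starting material
4 | (3aS,4R)-4-methyl-1,3,3a,4,5,6-hexahydroisobenzofuran-4-carbaldehyde (CHO cis to the furan CH2 at C3a) | C1OC[C@H]2C1=CCC[C@@]2(C)C=O | intermediate
5 | [(3aR,4R)-4-methyl-1,3,3a,4,5,6-hexahydroisobenzofuran-4-yl]methanol | C1OC[C@H]2C1=CCC[C@@]2(C)CO | intermediate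
6 | tert-butyldimethylsilyl ether of 5 | C1OC[C@H]2C1=CCC[C@@]2(C)CO[Si](C)(C)C(C)(C)C | intermediate
7 | buta-1,3-diene | C=CC=C | starting material
8 | propiolic acid | C#CC(=O)O | starting material
9 | cyclohexa-1,4-diene-1-carboxylic acid | OC(=O)C1=CCC=CC1 | intermediate
10 | bromo alcohol: 2-(bromomethyl)cyclohex-2-ene with 1-CH2OH and 6-methyl-6-CH2OTBS, CH2OH cis to CH2OTBS (C4, C5 as in 5) | BrCC1=CCC[C@@](C)(CO[Si](C)(C)C(C)(C)C)[C@H]1CO | intermediate (not isolated)
11 | C20 cyclohexa-1,4-diene-1-carboxylate of the ring A allylic alcohol, C6–OH free, C19–OTBS | O=C(OCC1=CCC[C@@](C)(CO[Si](C)(C)C(C)(C)C)[C@H]1CO)C1=CCC=CC1 | intermediate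
12 | C1/C10 epoxide of 11, epoxide oxygen cis to CH2OH | O=C(OC[C@]12O[C@H]1CC[C@@](C)(CO[Si](C)(C)C(C)(C)C)[C@H]2CO)C1=CCC=CC1 | intermediate
13 | tert-butyldiphenylsilyl ether of 12 (key-step substrate) | O=C(OC[C@]12O[C@H]1CC[C@@](C)(CO[Si](C)(C)C(C)(C)C)[C@H]2CO[Si](c1ccccc1)(c1ccccc1)C(C)(C)C)C1=CCC=CC1 | intermediate
14 | spirolactone: δ-lactone spiro at C10 to ring A and cis-fused to the cyclohexene ring C (C12=C13), C1–OH cis to C20, C9 attached on the ring A face opposite to C1–OH and C6 | O=C1OC[C@@]2([C@@H]3CC=CC[C@H]13)[C@@H](O)CC[C@@](C)(CO[Si](C)(C)C(C)(C)C)[C@H]2CO[Si](c1ccccc1)(c1ccccc1)C(C)(C)C | intermediate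
15 | C1 triethylsilyl ether of 14 | O=C1OC[C@@]2([C@@H]3CC=CC[C@H]13)[C@@H](O[Si](CC)(CC)CC)CC[C@@](C)(CO[Si](C)(C)C(C)(C)C)[C@H]2CO[Si](c1ccccc1)(c1ccccc1)C(C)(C)C | intermediate
16 | C8-(2-bromoprop-2-enyl) derivative of 15, bromoallyl cis to H9 | O=C1OC[C@@]2([C@@H]3CC=CC[C@]13CC(Br)=C)[C@@H](O[Si](CC)(CC)CC)CC[C@@](C)(CO[Si](C)(C)C(C)(C)C)[C@H]2CO[Si](c1ccccc1)(c1ccccc1)C(C)(C)C | intermediate
17 | 6,7-seco-ent-kaur-16-en-7,20-olide bearing 1-OTES, 19-OTBS, 6-OTBDPS (ring centres as in the target) | C=C1C[C@]23C[C@H]1CC[C@H]2[C@]1(COC3=O)[C@@H](O[Si](CC)(CC)CC)CC[C@@](C)(CO[Si](C)(C)C(C)(C)C)[C@H]1CO[Si](c1ccccc1)(c1ccccc1)C(C)(C)C | intermediate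
18 | 1,19-diol of 17 with 6-OTBDPS | C=C1C[C@]23C[C@H]1CC[C@H]2[C@]1(COC3=O)[C@@H](O)CC[C@@](C)(CO)[C@H]1CO[Si](c1ccccc1)(c1ccccc1)C(C)(C)C | intermediate (not isolated)
19 | 1,19-diacetate with 6-OTBDPS | C=C1C[C@]23C[C@H]1CC[C@H]2[C@]1(COC3=O)[C@@H](OC(C)=O)CC[C@@](C)(COC(C)=O)[C@H]1CO[Si](c1ccccc1)(c1ccccc1)C(C)(C)C | intermediate
20 | 15-hydroxy derivative of 19 (C15 epimers, configuration not defined) | C=C1C(O)[C@]23C[C@H]1CC[C@H]2[C@]1(COC3=O)[C@@H](OC(C)=O)CC[C@@](C)(COC(C)=O)[C@H]1CO[Si](c1ccccc1)(c1ccccc1)C(C)(C)C | intermediate (not isolated)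
21 | 15-oxo-16-ene with 6-OTBDPS | C=C1C(=O)[C@]23C[C@H]1CC[C@H]2[C@]1(COC3=O)[C@@H](OC(C)=O)CC[C@@](C)(COC(C)=O)[C@H]1CO[Si](c1ccccc1)(c1ccccc1)C(C)(C)C | intermediate
22 | CNP0105570.2: 1,19-diacetoxy-6-hydroxy-15-oxo-6,7-seco-ent-kaur-16-en-7,20-olide, (1S,4R,5R,8S,9S,10S,13R) | C=C1C(=O)[C@]23C[C@H]1CC[C@H]2[C@]1(COC3=O)[C@@H](OC(C)=O)CC[C@@](C)(COC(C)=O)[C@H]1CO | target

**Summary**

Total step count: 15. Longest linear sequence: 14 steps (steps 1–4 and 6–15; step 5 makes the acid partner).

**Steps most likely to fail**

1. Step 9 (proposed new method). The C10 radical may be reduced, eliminated to the alkene or quenched by hydrogen transfer before the rotamer-limited ester-tethered ring closure occurs, or the C9 face may be poorly discriminated.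
   Fallback, from 13 back to 15, all known reaction types: methanolysis of the dienoate of 13 (K2CO3, MeOH, 0 °C) should give the epoxy alcohol F1. Intermolecular Cp2TiCl-mediated reductive coupling of F1 with excess 2,2,2-trifluoroethyl acrylate (Cp2TiCl2, Mn, collidine·HCl, THF), the precedented open form of the same C9–C10 construction, should give after lactonisation at the C20 hydroxyl the spirolactone F2. TESOTf/2,6-lutidine gives the silyl ether F3. LiN(i-Pr)2 then PhSeBr gives the α-selenide F4, and H2O2 oxidation with syn-elimination gives the unsaturated lactone F5. An EtAlCl2-promoted Diels–Alder reaction of F5 with buta-1,3-diene 7, on the face of C8=C9 away from the C4/C5 arm, should build ring C and return to 15.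

2. Step 6. The bromoborane may also attack the TBS ether, the allylic bromide may form with transposition, or the bromo alcohol may re-close to the dihydrofuran before it is esterified.
   Fallback, from 6 back to 11: allylic oxidation of the ring OCH2 next to the alkene (CrO3·3,5-dimethylpyrazole, CH2Cl2, −20 °C) should give the butenolide F6. Reduction with i-Bu2AlH gives the diol F7. Selective acylation of the less hindered allylic primary hydroxyl with acid 9 (DCC, DMAP cat., CH2Cl2, −20 °C) returns to 11.

3. Step 12. The vinyl radical may close 6-endo, or the first-formed radical may rearrange through a cyclopropylcarbinyl radical to the bicyclo[2.2.2]octane, or the vinyl radical may be reduced before cyclisation.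
   Fallback, from 16 directly to 17: a reductive Heck cyclisation (Pd(OAc)2, PPh3, HCO2Na, DMF, 80 °C), in which zerovalent palladium inserts into the vinyl C–Br bond, the vinylpalladium adds 5-exo across C12=C13 and formate reduces the C12–Pd bond, avoiding free radicals altogether.

**Further compounds**

F1 | step 9 | epoxy alcohol from 13 (C20–OH free, C1/C10 epoxide, 19-OTBS, 6-OTBDPS) | OC[C@]12O[C@H]1CC[C@@](C)(CO[Si](C)(C)C(C)(C)C)[C@H]2CO[Si](c1ccccc1)(c1ccccc1)C(C)(C)C
F2 | step 9 | spiro δ-lactone with C8H2 and C9H2, C1–OH free | O=C1CC[C@]2(CO1)[C@@H](O)CC[C@@](C)(CO[Si](C)(C)C(C)(C)C)[C@H]2CO[Si](c1ccccc1)(c1ccccc1)C(C)(C)C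
F3 | step 9 | C1 triethylsilyl ether of F2 | O=C1CC[C@]2(CO1)[C@@H](O[Si](CC)(CC)CC)CC[C@@](C)(CO[Si](C)(C)C(C)(C)C)[C@H]2CO[Si](c1ccccc1)(c1ccccc1)C(C)(C)C
F4 | step 9 | C8 phenylselenide of F3 (C8 epimers) | O=C1C([Se]c3ccccc3)C[C@]2(CO1)[C@@H](O[Si](CC)(CC)CC)CC[C@@](C)(CO[Si](C)(C)C(C)(C)C)[C@H]2CO[Si](c1ccccc1)(c1ccccc1)C(C)(C)C
F5 | step 9 | C8=C9 unsaturated spirolactone | O=C1C=C[C@]2(CO1)[C@@H](O[Si](CC)(CC)CC)CC[C@@](C)(CO[Si](C)(C)C(C)(C)C)[C@H]2CO[Si](c1ccccc1)(c1ccccc1)C(C)(C)C
F6 | step 6 | butenolide from 6 (C20 carbonyl, lactone oxygen on C6) | O=C1OC[C@H]2C1=CCC[C@@]2(C)CO[Si](C)(C)C(C)(C)C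
F7 | step 6 | ring A diol (C20–OH and C6–OH free, 19-OTBS) | OCC1=CCC[C@@](C)(CO[Si](C)(C)C(C)(C)C)[C@H]1CO
F0 | step 12 | none | none
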